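**Assumption:** the target is taken exactly as encoded, i.e. (2S,6R,7R,8R) with a 1(10)Z olefin, a 4Z (ring-trans) olefin and an (E)-tiglate. Atoms are named by germacrane numbering: C6 = lactone carbinol, C7 = ring-fusion CH, C8 = CHOH, C2 = CH–O-tiglate, C15 = CH2OAc, C14 = ring methyl, C11–C13 = methylene-lactone carbons.

**Retrosynthetic overview**
1. Target ⇐ macrocycle 26 by ether cleavage and selective C15 acetylation, C2 tigloylation and C8 desilylation; the exocyclic methylene comes from Mannich methylenation of saturated lactone 23.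
2. Ring B (ten-membered carbocycle) ⇐ ring-closing metathesis forming the Z C1=C10 olefin of diene 22; C8 carbinol ⇐ asymmetric methallylboration of lactone aldehyde 20.
3. Ring A (trans γ-lactone, C6/C7) ⇐ key fragment union: intermolecular Evans syn-aldol of succinate imide 16 (C7, C8, C11, C12) with enal 13 (C1–C6, C15), then lactonisation.
4. Enal 13 ⇐ (S)-epichlorohydrin (C2 stereocentre) and a propargyl ether: alkynylation, ylide vinylation, trans-hydroalumination/iodination, alkoxymethyl Suzuki coupling.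
5. Order of ring formation: ring A (step 10), then ring B (step 15).

**Route**

Step 1
Reactants: 1 tert-butyldimethyl(prop-2-yn-1-yloxy)silane; 2 (S)-epichlorohydrin
Product: 3 (2S)-6-[(tert-butyldimethylsilyl)oxy]-1-chlorohex-4-yn-2-ol
Conditions: n-BuLi, THF, −78 °C; BF3·OEt2; then 2, −78 °C
Reagents that add atoms: none
Why: Yamaguchi–Hirao alkynylation: the BF3-activated epoxide is opened by the lithium acetylide at its unsubstituted carbon (SN2), so the stereocentre of 2 is carried over unchanged as C2.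

Step 2
Reactants: 3 (2S)-6-[(tert-butyldimethylsilyl)oxy]-1-chlorohex-4-yn-2-ol
Product: 5 (3S)-7-[(tert-butyldimethylsilyl)oxy]hept-1-en-5-yn-3-ol, via epoxide 4 (not isolated)
Conditions: Me3S+ I− (4 equiv), n-BuLi (3.8 equiv), THF, −10 °C → rt
Reagents that add atoms: trimethylsulfonium iodide, C[S+](C)C.[I-]
Why: The ylide first closes the chlorohydrin to the terminal epoxide, then opens it at CH2 and loses Me2S by elimination (Corey–Chaykovsky-type epoxide-to-allylic-alcohol homologation); the carbinol centre is not touched.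

Step 3
Reactants: 5 (3S)-7-[(tert-butyldimethylsilyl)oxy]hept-1-en-5-yn-3-ol
Product: 6 tert-butyl({(5S)-5-[(4-methoxybenzyl)oxy]hept-6-en-2-yn-1-yl}oxy)dimethylsilane
Conditions: NaH, 4-methoxybenzyl chloride, n-Bu4NI (cat.), THF/DMF, 0 °C → rt
Reagents that add atoms: 4-methoxybenzyl chloride, COc1ccc(CCl)cc1
Why: Williamson etherification of the secondary alkoxide; the linear alkyne keeps the silyl ether out of reach of the alkoxide, so no silyl migration.

Step 4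
Reactants: 6 tert-butyl({(5S)-5-[(4-methoxybenzyl)oxy]hept-6-en-2-yn-1-yl}oxy)dimethylsilane
Product: 7 (5S)-5-[(4-methoxybenzyl)oxy]hept-6-en-2-yn-1-ol
Conditions: n-Bu4NF, THF, 0 °C
Reagents that add atoms: none
Why: Fluoride desilylation frees the propargylic alcohol needed to direct the next step; the PMB ether is inert.

Step 5
Reactants: 7 (5S)-5-[(4-methoxybenzyl)oxy]hept-6-en-2-yn-1-ol
Product: 8 (2Z,5S)-3-iodo-5-[(4-methoxybenzyl)oxy]hepta-2,6-dien-1-ol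
Conditions: NaAlH2(OCH2CH2OMe)2, THF, 0 °C → rt; EtOAc; then I2, THF, −78 → 0 °C; aq. Na2S2O3 / potassium sodium tartrate
Reagents that add atoms: iodine, II
Why: Hydroxyl-directed trans-hydroalumination of the propargylic alcohol puts aluminium on the distal alkyne carbon cis to CH2OH; iodinolysis with retention gives the Z-iodide that fixes the C4=C5 geometry.

Step 6
Reactants: 9 4-methoxybenzyl alcohol; 10 potassium (bromomethyl)trifluoroborate
Product: 11 potassium trifluoro{[(4-methoxybenzyl)oxy]methyl}borate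
Conditions: NaH, 9 (3 equiv), THF, 0 °C; then 10, rt
Reagents that add atoms: none
Why: SN2 displacement of bromide from the bromomethyltrifluoroborate by the alkoxide gives an air-stable alkoxymethyl nucleophile.

Step 7
Reactants: 8 (2Z,5S)-3-iodo-5-[(4-methoxybenzyl)oxy]hepta-2,6-dien-1-ol; 11 potassium trifluoro{[(4-methoxybenzyl)oxy]methyl}borate
Product: 12 (2Z,5S)-5-[(4-methoxybenzyl)oxy]-3-{[(4-methoxybenzyl)oxy]methyl}hepta-2,6-dien-1-ol
Conditions: Pd(OAc)2 (5 mol %), RuPhos (10 mol %), Cs2CO3, 1,4-dioxane/H2O 10:1, 90 °C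
Reagents that add atoms: none
Why: Suzuki–Miyaura coupling of an alkoxymethyltrifluoroborate (no β-hydrogens) with the alkenyl iodide proceeds with retention, so the protected C15 carbon ends up cis to C6 as the target requires.

Step 8
Reactants: 12 (2Z,5S)-5-[(4-methoxybenzyl)oxy]-3-{[(4-methoxybenzyl)oxy]methyl}hepta-2,6-dien-1-ol
Product: 13 (2Z,5S)-5-[(4-methoxybenzyl)oxy]-3-{[(4-methoxybenzyl)oxy]methyl}hepta-2,6-dienal
Conditions: MnO2 (activated, excess), CH2Cl2, rt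
Reagents that add atoms: none
Why: Heterogeneous allylic oxidation with MnO2 is neutral and selective for the allylic primary alcohol and does not isomerise the olefin.

Step 9
Reactants: 14 (4S)-4-benzyl-1,3-oxazolidin-2-one; 15 methyl 4-chloro-4-oxobutanoate
Product: 16 methyl 4-[(4S)-4-benzyl-2-oxo-1,3-oxazolidin-3-yl]-4-oxobutanoate
Conditions: n-BuLi, THF, −78 °C; then 15, −78 → 0 °C
Reagents that add atoms: none
Why: N-acylation of the lithiated oxazolidinone by the acid chloride, which reacts far faster than the methyl ester.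

Step 10
Reactants: 16 methyl 4-[(4S)-4-benzyl-2-oxo-1,3-oxazolidin-3-yl]-4-oxobutanoate; 13 (2Z,5S)-5-[(4-methoxybenzyl)oxy]-3-{[(4-methoxybenzyl)oxy]methyl}hepta-2,6-dienal
Product: 18 (4S)-4-benzyl-3-{[(2R,3S)-2-[(1Z,4S)-4-[(4-methoxybenzyl)oxy]-2-{[(4-methoxybenzyl)oxy]methyl}hexa-1,5-dien-1-yl]-5-oxooxolan-3-yl]carbonyl}-1,3-oxazolidin-2-one, via aldol adduct 17 (not isolated)
Conditions: Bu2BOTf, i-Pr2NEt, CH2Cl2, −78 → 0 °C; 13, −78 → 0 °C; pH 7 buffer, MeOH, H2O2, 0 °C; then PPTS (cat.), CH2Cl2, rt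
Reagents that add atoms: none
Why: Evans syn-aldol: the Z boron enolate forms only at the imide and adds through a Zimmerman–Traxler chair on the face away from the benzyl group, setting C6 (R) and C7 in the syn sense; the new C6 hydroxyl then closes onto the methyl ester to give the trans γ-lactone (ring A).

Step 11
Reactants: 18 (4S)-4-benzyl-3-{[(2R,3S)-2-[(1Z,4S)-4-[(4-methoxybenzyl)oxy]-2-{[(4-methoxybenzyl)oxy]methyl}hexa-1,5-dien-1-yl]-5-oxooxolan-3-yl]carbonyl}-1,3-oxazolidin-2-one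
Product: 19 (4R,5R)-4-(hydroxymethyl)-5-[(1Z,4S)-4-[(4-methoxybenzyl)oxy]-2-{[(4-methoxybenzyl)oxy]methyl}hexa-1,5-dien-1-yl]oxolan-2-one
Conditions: NaBH4, THF/H2O 4:1, 0 °C, short reaction time
Reagents that add atoms: none
Why: Chemoselective hydride reduction of the activated exocyclic imide carbonyl, which reacts faster than the γ-lactone; the auxiliary is released intact and no stereocentre is touched.

Step 12
Reactants: 19 (4R,5R)-4-(hydroxymethyl)-5-[(1Z,4S)-4-[(4-methoxybenzyl)oxy]-2-{[(4-methoxybenzyl)oxy]methyl}hexa-1,5-dien-1-yl]oxolan-2-one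
Product: 20 (2R,3S)-2-[(1Z,4S)-4-[(4-methoxybenzyl)oxy]-2-{[(4-methoxybenzyl)oxy]methyl}hexa-1,5-dien-1-yl]-5-oxooxolane-3-carbaldehyde
Conditions: Dess–Martin periodinane, CH2Cl2, 0 °C → rt; aq. NaHCO3/Na2S2O3 work-up; used at once
Reagents that add atoms: none
Why: Dess–Martin oxidation is non-basic, so the α-stereocentre C7 is not epimerised and the β-acyloxy aldehyde does not eliminate.

Step 13
Reactants: 20 (2R,3S)-2-[(1Z,4S)-4-[(4-methoxybenzyl)oxy]-2-{[(4-methoxybenzyl)oxy]methyl}hexa-1,5-dien-1-yl]-5-oxooxolane-3-carbaldehyde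
Product: 21 (4R,5R)-4-[(1R)-1-hydroxy-3-methylbut-3-en-1-yl]-5-[(1Z,4S)-4-[(4-methoxybenzyl)oxy]-2-{[(4-methoxybenzyl)oxy]methyl}hexa-1,5-dien-1-yl]oxolan-2-one
Conditions: (+)-Ipc2BOMe [(−)-α-pinene series], 2-methylallylmagnesium chloride, Et2O, −78 °C → rt; then 20, Et2O, −78 °C; NaBO3·4H2O, THF/H2O, rt
Reagents that add atoms: 2-methylallylmagnesium chloride, C=C(C)C[Mg]Cl (transferred through the borane it forms in the flask)
Why: Brown asymmetric methallylboration through a closed chair transition state; the chiral borane, not the substrate, selects the aldehyde face and sets C8 as (R), anti to the C6 oxygen.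

Step 14
Reactants: 21 (4R,5R)-4-[(1R)-1-hydroxy-3-methylbut-3-en-1-yl]-5-[(1Z,4S)-4-[(4-methoxybenzyl)oxy]-2-{[(4-methoxybenzyl)oxy]methyl}hexa-1,5-dien-1-yl]oxolan-2-one
Product: 22 (4S,5R)-4-[(1R)-1-[(tert-butyldimethylsilyl)oxy]-3-methylbut-3-en-1-yl]-5-[(1Z,4S)-4-[(4-methoxybenzyl)oxy]-2-{[(4-methoxybenzyl)oxy]methyl}hexa-1,5-dien-1-yl]oxolan-2-one
Conditions: TBSOTf, 2,6-lutidine, CH2Cl2, −78 → 0 °C
Reagents that add atoms: tert-butyldimethylsilyl trifluoromethanesulfonate, CC(C)(C)[Si](C)(C)OS(=O)(=O)C(F)(F)F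
Why: Silylation of the hindered secondary alcohol with the silyl triflate; it blocks translactonisation to C8 and keeps C8–OH out of the later acylations.

Step 15
Reactants: 22 (4S,5R)-4-[(1R)-1-[(tert-butyldimethylsilyl)oxy]-3-methylbut-3-en-1-yl]-5-[(1Z,4S)-4-[(4-methoxybenzyl)oxy]-2-{[(4-methoxybenzyl)oxy]methyl}hexa-1,5-dien-1-yl]oxolan-2-one
Product: 23 (3aS,4R,6Z,8S,10Z,11aR)-4-[(tert-butyldimethylsilyl)oxy]-8-[(4-methoxybenzyl)oxy]-10-{[(4-methoxybenzyl)oxy]methyl}-6-methyl-3a,4,5,8,9,11a-hexahydrocyclodeca[b]furan-2(3H)-one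
Conditions: second-generation Grubbs catalyst (H2IMes)(PCy3)Cl2Ru=CHPh (2 × 10 mol %), 1,4-benzoquinone (20 mol %), toluene (0.5 mM), 80 °C
Reagents that add atoms: none
Why: Ring-closing metathesis: ruthenium loads on the monosubstituted vinyl group and closes onto the 1,1-disubstituted olefin with loss of ethene; in a ten-membered ring that already holds one trans olefin the new trisubstituted olefin forms as the less strained cis (Z) isomer (ring B).

Step 16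
Reactants: 23 (3aS,4R,6Z,8S,10Z,11aR)-4-[(tert-butyldimethylsilyl)oxy]-8-[(4-methoxybenzyl)oxy]-10-{[(4-methoxybenzyl)oxy]methyl}-6-methyl-3a,4,5,8,9,11a-hexahydrocyclodeca[b]furan-2(3H)-one
Product: 26 (3aS,4R,6Z,8S,10Z,11aR)-4-[(tert-butyldimethylsilyl)oxy]-8-[(4-methoxybenzyl)oxy]-10-{[(4-methoxybenzyl)oxy]methyl}-6-methyl-3-methylidene-3a,4,5,8,9,11a-hexahydrocyclodeca[b]furan-2(3H)-one, via Mannich base 24 (not isolated), via ammonium iodide 25 (not isolated)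
Conditions: LiN(i-Pr)2, THF, −78 °C; CH2=NMe2+ I−, −78 °C → rt; MeI, MeOH, rt; aq. NaHCO3, CH2Cl2, rt
Reagents that add atoms: N,N-dimethylmethyleneiminium iodide (Eschenmoser's salt), C=[N+](C)C.[I-]; iodomethane, CI (its carbon is carried only in 25 and leaves as trimethylamine)
Why: Mannich aminomethylation of the lactone enolate (only ethers are present, so C11 is the only acidic site), then quaternisation and β-elimination give the α-methylene lactone; the C11 centre of 24/25 is destroyed, so its configuration is irrelevant.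

Step 17
Reactants: 26 (3aS,4R,6Z,8S,10Z,11aR)-4-[(tert-butyldimethylsilyl)oxy]-8-[(4-methoxybenzyl)oxy]-10-{[(4-methoxybenzyl)oxy]methyl}-6-methyl-3-methylidene-3a,4,5,8,9,11a-hexahydrocyclodeca[b]furan-2(3H)-one
Product: 27 (3aS,4R,6Z,8S,10Z,11aR)-4-[(tert-butyldimethylsilyl)oxy]-8-hydroxy-10-(hydroxymethyl)-6-methyl-3-methylidene-3a,4,5,8,9,11a-hexahydrocyclodeca[b]furan-2(3H)-one
Conditions: DDQ (2.5 equiv), CH2Cl2/pH 7 buffer 10:1, 0 °C
Reagents that add atoms: none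
Why: Oxidative cleavage of both PMB ethers by DDQ (hydride abstraction, hydrolysis of the oxocarbenium ion); the silyl ether, the olefins and the methylene lactone are inert under these buffered conditions.

Step 18
Reactants: 27 (3aS,4R,6Z,8S,10Z,11aR)-4-[(tert-butyldimethylsilyl)oxy]-8-hydroxy-10-(hydroxymethyl)-6-methyl-3-methylidene-3a,4,5,8,9,11a-hexahydrocyclodeca[b]furan-2(3H)-one
Product: 28 [(3aS,4R,6Z,8S,10Z,11aR)-4-[(tert-butyldimethylsilyl)oxy]-8-hydroxy-6-methyl-3-methylidene-2-oxo-2,3,3a,4,5,8,9,11a-octahydrocyclodeca[b]furan-10-yl]methyl acetate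
Conditions: AcCl (1.1 equiv), 2,4,6-collidine, CH2Cl2, −78 °C
Reagents that add atoms: acetyl chloride, CC(Cl)=O
Why: Kinetically selective acylation: the primary allylic C15 hydroxyl reacts with the acylpyridinium far faster than the secondary C2 hydroxyl at −78 °C.

Step 19
Reactants: 28 [(3aS,4R,6Z,8S,10Z,11aR)-4-[(tert-butyldimethylsilyl)oxy]-8-hydroxy-6-methyl-3-methylidene-2-oxo-2,3,3a,4,5,8,9,11a-octahydrocyclodeca[b]furan-10-yl]methyl acetate; 29 (2E)-2-methylbut-2-enoyl chloride (tigloyl chloride)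
Product: 30 (3aS,4R,6Z,8S,10Z,11aR)-10-(acetoxymethyl)-4-[(tert-butyldimethylsilyl)oxy]-6-methyl-3-methylidene-2-oxo-2,3,3a,4,5,8,9,11a-octahydrocyclodeca[b]furan-8-yl (2E)-2-methylbut-2-enoate
Conditions: 29 (3 equiv), pyridine, DMAP (cat.), CH2Cl2, 0 °C → rt
Reagents that add atoms: none
Why: DMAP-catalysed acylation of the only free hydroxyl (C2) with retention at carbon; the E (tiglate) geometry is the stable one and pyridine is too weak a base to deconjugate the acyl chloride.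

Step 20
Reactants: 30 (3aS,4R,6Z,8S,10Z,11aR)-10-(acetoxymethyl)-4-[(tert-butyldimethylsilyl)oxy]-6-methyl-3-methylidene-2-oxo-2,3,3a,4,5,8,9,11a-octahydrocyclodeca[b]furan-8-yl (2E)-2-methylbut-2-enoate
Product: 31 (3aR,4R,6Z,8S,10Z,11aR)-10-(acetoxymethyl)-4-hydroxy-6-methyl-3-methylidene-2-oxo-2,3,3a,4,5,8,9,11a-octahydrocyclodeca[b]furan-8-yl (2E)-2-methylbut-2-enoate (target)
Conditions: HF·pyridine, pyridine/THF, 0 °C → rt
Reagents that add atoms: none
Why: Fluoride desilylation under buffered acidic conditions leaves the acetate, the tiglate and the methylene lactone intact; the freed 8-hydroxyl is cis to the C7 side chain and so does not translactonise from the trans-fused lactone.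

**Compound list**
1 | tert-butyldimethyl(prop-2-yn-1-yloxy)silane | C#CCO[Si](C)(C)C(C)(C)C | starting material
2 | (S)-epichlorohydrin | ClC[C@@H]1CO1 | starting material
3 | (2S)-6-[(tert-butyldimethylsilyl)oxy]-1-chlorohex-4-yn-2-ol | ClC[C@@H](O)CC#CCO[Si](C)(C)C(C)(C)C | intermediate
4 | tert-butyldimethyl({4-[(2S)-oxiran-2-yl]but-2-yn-1-yl}oxy)silane | C1[C@@H](O1)CC#CCO[Si](C)(C)C(C)(C)C | intermediate (not isolated)
5 | (3S)-7-[(tert-butyldimethylsilyl)oxy]hept-1-en-5-yn-3-ol | C=C[C@@H](O)CC#CCO[Si](C)(C)C(C)(C)C | intermediate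
6 | tert-butyl({(5S)-5-[(4-methoxybenzyl)oxy]hept-6-en-2-yn-1-yl}oxy)dimethylsilane | C=C[C@@H](OCc1ccc(OC)cc1)CC#CCO[Si](C)(C)C(C)(C)C | intermediate
7 | (5S)-5-[(4-methoxybenzyl)oxy]hept-6-en-2-yn-1-ol | C=C[C@@H](OCc1ccc(OC)cc1)CC#CCO | intermediate
8 | (2Z,5S)-3-iodo-5-[(4-methoxybenzyl)oxy]hepta-2,6-dien-1-ol | C=C[C@@H](OCc1ccc(OC)cc1)C/C(I)=C/CO | intermediate
9 | 4-methoxybenzyl alcohol | COc1ccc(CO)cc1 | starting material
10 | potassium (bromomethyl)trifluoroborate | [K+].BrC[B-](F)(F)F | starting material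
11 | potassium trifluoro{[(4-methoxybenzyl)oxy]methyl}borate | [K+].COc1ccc(COC[B-](F)(F)F)cc1 | intermediate
12 | (2Z,5S)-5-[(4-methoxybenzyl)oxy]-3-{[(4-methoxybenzyl)oxy]methyl}hepta-2,6-dien-1-ol | C=C[C@@H](OCc1ccc(OC)cc1)C/C(COCc1ccc(OC)cc1)=C/CO | intermediate
13 | (2Z,5S)-5-[(4-methoxybenzyl)oxy]-3-{[(4-methoxybenzyl)oxy]methyl}hepta-2,6-dienal | C=C[C@@H](OCc1ccc(OC)cc1)C/C(COCc1ccc(OC)cc1)=C/C=O | intermediate
14 | (4S)-4-benzyl-1,3-oxazolidin-2-one | O=C1N[C@@H](Cc2ccccc2)CO1 | starting material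
15 | methyl 4-chloro-4-oxobutanoate | COC(=O)CCC(Cl)=O | starting material
16 | methyl 4-[(4S)-4-benzyl-2-oxo-1,3-oxazolidin-3-yl]-4-oxobutanoate | COC(=O)CCC(=O)N1[C@@H](Cc2ccccc2)COC1=O | intermediate
17 | methyl (3S,4R,5Z,8S)-3-{[(4S)-4-benzyl-2-oxo-1,3-oxazolidin-3-yl]carbonyl}-4-hydroxy-8-[(4-methoxybenzyl)oxy]-6-{[(4-methoxybenzyl)oxy]methyl}deca-5,9-dienoate | COC(=O)C[C@H](C(=O)N1[C@@H](Cc2ccccc2)COC1=O)[C@H](O)/C=C(\COCc1ccc(OC)cc1)C[C@H](OCc1ccc(OC)cc1)C=C | intermediate (not isolated)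
18 | (4S)-4-benzyl-3-{[(2R,3S)-2-[(1Z,4S)-4-[(4-methoxybenzyl)oxy]-2-{[(4-methoxybenzyl)oxy]methyl}hexa-1,5-dien-1-yl]-5-oxooxolan-3-yl]carbonyl}-1,3-oxazolidin-2-one | O=C1C[C@H](C(=O)N2[C@@H](Cc3ccccc3)COC2=O)[C@@H](/C=C(\COCc2ccc(OC)cc2)C[C@H](OCc2ccc(OC)cc2)C=C)O1 | intermediate
19 | (4R,5R)-4-(hydroxymethyl)-5-[(1Z,4S)-4-[(4-methoxybenzyl)oxy]-2-{[(4-methoxybenzyl)oxy]methyl}hexa-1,5-dien-1-yl]oxolan-2-one | O=C1C[C@H](CO)[C@@H](/C=C(\COCc2ccc(OC)cc2)C[C@H](OCc2ccc(OC)cc2)C=C)O1 | intermediate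
20 | (2R,3S)-2-[(1Z,4S)-4-[(4-methoxybenzyl)oxy]-2-{[(4-methoxybenzyl)oxy]methyl}hexa-1,5-dien-1-yl]-5-oxooxolane-3-carbaldehyde | O=C1C[C@H](C=O)[C@@H](/C=C(\COCc2ccc(OC)cc2)C[C@H](OCc2ccc(OC)cc2)C=C)O1 | intermediate
21 | (4R,5R)-4-[(1R)-1-hydroxy-3-methylbut-3-en-1-yl]-5-[(1Z,4S)-4-[(4-methoxybenzyl)oxy]-2-{[(4-methoxybenzyl)oxy]methyl}hexa-1,5-dien-1-yl]oxolan-2-one | O=C1C[C@H]([C@H](O)CC(C)=C)[C@@H](/C=C(\COCc2ccc(OC)cc2)C[C@H](OCc2ccc(OC)cc2)C=C)O1 | intermediate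
22 | (4S,5R)-4-[(1R)-1-[(tert-butyldimethylsilyl)oxy]-3-methylbut-3-en-1-yl]-5-[(1Z,4S)-4-[(4-methoxybenzyl)oxy]-2-{[(4-methoxybenzyl)oxy]methyl}hexa-1,5-dien-1-yl]oxolan-2-one | O=C1C[C@H]([C@H](O[Si](C)(C)C(C)(C)C)CC(C)=C)[C@@H](/C=C(\COCc2ccc(OC)cc2)C[C@H](OCc2ccc(OC)cc2)C=C)O1 | intermediate
23 | (3aS,4R,6Z,8S,10Z,11aR)-4-[(tert-butyldimethylsilyl)oxy]-8-[(4-methoxybenzyl)oxy]-10-{[(4-methoxybenzyl)oxy]methyl}-6-methyl-3a,4,5,8,9,11a-hexahydrocyclodeca[b]furan-2(3H)-one | C1C(=O)O[C@@H]2/C=C(\COCc3ccc(OC)cc3)C[C@H](OCc3ccc(OC)cc3)/C=C(/C)C[C@@H](O[Si](C)(C)C(C)(C)C)[C@@H]12 | intermediate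
24 | 3-[(dimethylamino)methyl] derivative of 23 (both C3 epimers, configuration not defined) | CN(C)CC1C(=O)O[C@@H]2/C=C(\COCc3ccc(OC)cc3)C[C@H](OCc3ccc(OC)cc3)/C=C(/C)C[C@@H](O[Si](C)(C)C(C)(C)C)[C@@H]12 | intermediate (not isolated)
25 | 3-[(trimethylammonio)methyl] derivative of 23, iodide (both C3 epimers) | C[N+](C)(C)CC1C(=O)O[C@@H]2/C=C(\COCc3ccc(OC)cc3)C[C@H](OCc3ccc(OC)cc3)/C=C(/C)C[C@@H](O[Si](C)(C)C(C)(C)C)[C@@H]12.[I-] | intermediate (not isolated)
26 | (3aS,4R,6Z,8S,10Z,11aR)-4-[(tert-butyldimethylsilyl)oxy]-8-[(4-methoxybenzyl)oxy]-10-{[(4-methoxybenzyl)oxy]methyl}-6-methyl-3-methylidene-3a,4,5,8,9,11a-hexahydrocyclodeca[b]furan-2(3H)-one | C=C1C(=O)O[C@@H]2/C=C(\COCc3ccc(OC)cc3)C[C@H](OCc3ccc(OC)cc3)/C=C(/C)C[C@@H](O[Si](C)(C)C(C)(C)C)[C@@H]12 | intermediate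
27 | (3aS,4R,6Z,8S,10Z,11aR)-4-[(tert-butyldimethylsilyl)oxy]-8-hydroxy-10-(hydroxymethyl)-6-methyl-3-methylidene-3a,4,5,8,9,11a-hexahydrocyclodeca[b]furan-2(3H)-one | C=C1C(=O)O[C@@H]2/C=C(\CO)C[C@H](O)/C=C(/C)C[C@@H](O[Si](C)(C)C(C)(C)C)[C@@H]12 | intermediate
28 | [(3aS,4R,6Z,8S,10Z,11aR)-4-[(tert-butyldimethylsilyl)oxy]-8-hydroxy-6-methyl-3-methylidene-2-oxo-2,3,3a,4,5,8,9,11a-octahydrocyclodeca[b]furan-10-yl]methyl acetate | C=C1C(=O)O[C@@H]2/C=C(\COC(C)=O)C[C@H](O)/C=C(/C)C[C@@H](O[Si](C)(C)C(C)(C)C)[C@@H]12 | intermediate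
29 | (2E)-2-methylbut-2-enoyl chloride (tigloyl chloride) | C/C=C(\C)C(Cl)=O | starting material
30 | (3aS,4R,6Z,8S,10Z,11aR)-10-(acetoxymethyl)-4-[(tert-butyldimethylsilyl)oxy]-6-methyl-3-methylidene-2-oxo-2,3,3a,4,5,8,9,11a-octahydrocyclodeca[b]furan-8-yl (2E)-2-methylbut-2-enoate | C=C1C(=O)O[C@@H]2/C=C(\COC(C)=O)C[C@H](OC(=O)/C(C)=C/C)/C=C(/C)C[C@@H](O[Si](C)(C)C(C)(C)C)[C@@H]12 | intermediate
31 | (3aR,4R,6Z,8S,10Z,11aR)-10-(acetoxymethyl)-4-hydroxy-6-methyl-3-methylidene-2-oxo-2,3,3a,4,5,8,9,11a-octahydrocyclodeca[b]furan-8-yl (2E)-2-methylbut-2-enoate | C=C1C(=O)O[C@@H]2/C=C(\COC(C)=O)C[C@H](OC(=O)/C(C)=C/C)/C=C(/C)C[C@@H](O)[C@@H]12 | target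

**Totals**
Total steps: 20. Longest linear sequence: 18 steps (steps 1–5, 7, 8, 10–20).

**Steps most likely to fail, with fallbacks**

Step 15 (ring-closing metathesis to the ten-membered ring). A strained ring with a trisubstituted olefin must form against dimerisation and against attack of ruthenium on the C4=C5 olefin. Fallback, setting out from 22: the lactone is reduced with LiBH4 (THF, 0 °C) to the open 1,4-diol, the seco-diol F1. The metathesis is then run on this more flexible diene (second-generation Hoveyda–Grubbs catalyst (H2IMes)Cl2Ru=CH(C6H4-2-O-i-Pr), toluene, 1 mM, 80 °C) to give the macrocyclic diol F2. Oxidative lactonisation (TEMPO cat., PhI(OAc)2, CH2Cl2; primary alcohol to aldehyde, lactol with the C6 hydroxyl, then lactone) re-forms ring A and comes back to the route at 23.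

Step 13 (methallylboration of the epimerisable β-acyloxy aldehyde; C8 configuration depends on reagent control). Fallback, setting out from 20: the methallyl group is added without stereocontrol by a Barbier reaction (2-methylallyl bromide, indium powder, THF/H2O, rt) to give the mixture of C8-epimeric carbinols F3. These are oxidised with Dess–Martin periodinane to the β,γ-unsaturated ketone F4. Substrate-controlled reduction with LiBH(s-Bu)3 (THF, −78 °C) delivers hydride anti to the C6-bearing ring carbon (Felkin–Anh) and comes back at 21; any 8-epimer is recycled through F4.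

Step 7 (alkoxymethyl Suzuki coupling on an alkenyl iodide with a free allylic alcohol). Fallback, setting out from 8: the primary alcohol is silylated (TBSCl, imidazole, DMF) to the silyl ether F5. Carbonylation (Pd(PPh3)4, CO 1 atm, MeOH, Et3N, DMF, 60 °C) gives, with retention, the methyl ester F6. Reduction with i-Bu2AlH (CH2Cl2, −78 °C) gives the allylic alcohol F7, which is etherified under acid catalysis (4-methoxybenzyl trichloroacetimidate, La(OTf)3 cat., toluene, no base, so no silyl migration) to the bis-PMB silyl ether F8. n-Bu4NF in THF then comes back at 12.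

**Further compounds**
F1 | step 15 | (3S,4R,5Z,8S)-3-[(1R)-1-[(tert-butyldimethylsilyl)oxy]-3-methylbut-3-en-1-yl]-8-[(4-methoxybenzyl)oxy]-6-{[(4-methoxybenzyl)oxy]methyl}deca-5,9-diene-1,4-diol | OCC[C@H]([C@H](O[Si](C)(C)C(C)(C)C)CC(C)=C)[C@H](O)/C=C(\COCc1ccc(OC)cc1)C[C@H](OCc1ccc(OC)cc1)C=C
F2 | step 15 | 2-[(1S,2R,3Z,6S,7Z,10R)-10-[(tert-butyldimethylsilyl)oxy]-2-hydroxy-6-[(4-methoxybenzyl)oxy]-4-{[(4-methoxybenzyl)oxy]methyl}-8-methylcyclodeca-3,7-dien-1-yl]ethan-1-ol | OCC[C@H]1[C@H](O)/C=C(\COCc2ccc(OC)cc2)C[C@H](OCc2ccc(OC)cc2)/C=C(/C)C[C@H]1O[Si](C)(C)C(C)(C)C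
F3 | step 13 | (4R,5R)-4-(1-hydroxy-3-methylbut-3-en-1-yl)-5-[(1Z,4S)-4-[(4-methoxybenzyl)oxy]-2-{[(4-methoxybenzyl)oxy]methyl}hexa-1,5-dien-1-yl]oxolan-2-one, both carbinol epimers | O=C1C[C@H](C(O)CC(C)=C)[C@@H](/C=C(\COCc2ccc(OC)cc2)C[C@H](OCc2ccc(OC)cc2)C=C)O1
F4 | step 13 | (4S,5R)-4-(3-methylbut-3-enoyl)-5-[(1Z,4S)-4-[(4-methoxybenzyl)oxy]-2-{[(4-methoxybenzyl)oxy]methyl}hexa-1,5-dien-1-yl]oxolan-2-one | O=C1C[C@H](C(=O)CC(C)=C)[C@@H](/C=C(\COCc2ccc(OC)cc2)C[C@H](OCc2ccc(OC)cc2)C=C)O1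
F5 | step 7 | tert-butyl{[(2Z,5S)-3-iodo-5-[(4-methoxybenzyl)oxy]hepta-2,6-dien-1-yl]oxy}dimethylsilane | C=C[C@@H](OCc1ccc(OC)cc1)C/C(I)=C/CO[Si](C)(C)C(C)(C)C
F6 | step 7 | methyl (2Z,4S)-2-{2-[(tert-butyldimethylsilyl)oxy]ethylidene}-4-[(4-methoxybenzyl)oxy]hex-5-enoate | C=C[C@@H](OCc1ccc(OC)cc1)C/C(C(=O)OC)=C/CO[Si](C)(C)C(C)(C)C
F7 | step 7 | (2Z,4S)-2-{2-[(tert-butyldimethylsilyl)oxy]ethylidene}-4-[(4-methoxybenzyl)oxy]hex-5-en-1-ol | C=C[C@@H](OCc1ccc(OC)cc1)C/C(CO)=C/CO[Si](C)(C)C(C)(C)C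
F8 | step 7 | tert-butyl{[(2Z,5S)-5-[(4-methoxybenzyl)oxy]-3-{[(4-methoxybenzyl)oxy]methyl}hepta-2,6-dien-1-yl]oxy}dimethylsilane | C=C[C@@H](OCc1ccc(OC)cc1)C/C(COCc1ccc(OC)cc1)=C/CO[Si](C)(C)C(C)(C)C
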